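The route rests on undoing the C6–O and C9–O bonds together (chain numbered from the free carbinol C1 to the acetoxymethyl C16). The C6 hydroxyl and the butenolide ring oxygen on C9 sit 1,4 and cis across C7–C8, the imprint of one O2 molecule added to a 6E,8E-diene. Singlet-oxygen [4+2] cycloaddition to an achiral, acyclic dienyne, assembled by Sonogashira coupling of a nerol-derived dienyl iodide with a Z-enyne, therefore installs both oxygens in one operation through a temporary cis-dioxine ring. The derived Z-ene-1,4-diol then directs epoxidation to set C7, and the C10≡C11 alkyne becomes the butenolide by hydroalumination, iodination and carbonylation.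

Key step: step 8

Remark: locants C1 to C16 follow the chain as defined above and C19 is the lactone carbonyl carbon.
Remark: the cis-dioxine and the ene-diol formed in step 8 are racemic and are drawn as the enantiomer that is carried on.
Remark: in step 9 it is assumed that the lipase treats the alkynyl group on C9 as the smaller and the Z-alkenyl group as the larger substituent, and that the more hindered C6 carbinol is not acylated.

Step 1
Reactants: 1 nerol
Product: 2 neryl tert-butyldiphenylsilyl ether
Conditions: TBDPSCl, imidazole, CH2Cl2, 0 °C to rt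
Reagents that add atoms: tert-butyl(chloro)diphenylsilane, CC(C)(C)[Si](Cl)(c1ccccc1)c1ccccc1
Why: Imidazole-promoted O-silylation of the primary allylic alcohol (silyl ether formation) installs a group that should survive every later step and is cleaved only by fluoride at the end.

Step 2
Reactants: 2 neryl tert-butyldiphenylsilyl ether
Product: 3 (2E,6Z)-8-[(tert-butyldiphenylsilyl)oxy]-2,6-dimethylocta-2,6-dien-1-ol
Conditions: SeO2 (cat.), t-BuOOH, salicylic acid (cat.), CH2Cl2, 0 °C to rt
Reagents that add atoms: tert-butyl hydroperoxide, CC(C)(C)OO (its oxygen atom is passed on by catalytic selenium dioxide, O=[Se]=O)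
Why: Selenium dioxide allylic oxidation (ene reaction followed by [2,3]-sigmatropic shift, the hydroperoxide being the terminal oxidant) should attack the more electron-rich distal alkene at its E-methyl group, since the C2=C3 alkene is deactivated by the allylic silyloxy group, and the new allylic alcohol stays E.

Step 3
Reactants: 3 (2E,6Z)-8-[(tert-butyldiphenylsilyl)oxy]-2,6-dimethylocta-2,6-dien-1-ol
Product: 4 (2E,6Z)-8-[(tert-butyldiphenylsilyl)oxy]-2,6-dimethylocta-2,6-dienal
Conditions: MnO2, CH2Cl2, rt
Reagents that add atoms: none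
Why: Manganese dioxide oxidation is selective for allylic alcohols, stops at the enal and touches neither the E-alkene geometry nor the silyl ether.

Step 4
Reactants: 4 (2E,6Z)-8-[(tert-butyldiphenylsilyl)oxy]-2,6-dimethylocta-2,6-dienal; 5 iodoform
Product: 6 tert-butyl{[(2Z,6E,8E)-9-iodo-3,7-dimethylnona-2,6,8-trien-1-yl]oxy}diphenylsilane
Conditions: CrCl2, CHI3, THF/1,4-dioxane, 0 °C to rt
Reagents that add atoms: iodoform (5), IC(I)I
Why: Takai iodo-olefination: the gem-dichromium carbenoid formed from iodoform and CrCl2 adds to the aldehyde and eliminates to give the E-vinyl iodide, a reaction that also serves α-branched enals and here delivers C9.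

Step 5
Reactants: 7 5-chloropent-1-yne
Product: 9 (pent-4-yn-1-yl)triphenylphosphonium iodide, via 5-iodopent-1-yne 8 (not isolated)
Conditions: NaI, PPh3, MeCN, reflux
Reagents that add atoms: sodium iodide, [Na+].[I-]; triphenylphosphine, c1ccc(cc1)P(c1ccccc1)c1ccccc1
Why: Finkelstein exchange turns the primary chloride into the iodide in the flask, which quaternises triphenylphosphine by SN2 substitution while the terminal alkyne is a spectator.

Step 6
Reactants: 9 (pent-4-yn-1-yl)triphenylphosphonium iodide; 10 1-[(tert-butyldimethylsilyl)oxy]propan-2-one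
Product: 12 (2Z)-2-methylhept-2-en-6-yn-1-ol tert-butyldimethylsilyl ether, via ylide 11 (not isolated)
Conditions: KN(SiMe3)2 (1.0 equiv), THF, −78 to 0 °C; then 10, −78 °C to rt
Reagents that add atoms: none
Why: Wittig olefination of a non-stabilised ylide with an α-silyloxy methyl ketone is known to place the oxygenated CH2 group cis to the ylide chain, which sets the Z geometry of C14=C15; the phosphonium α-hydrogens are more acidic than the alkyne C–H, so one equivalent of base should give the ylide cleanly.

Step 7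
Reactants: 6 tert-butyl{[(2Z,6E,8E)-9-iodo-3,7-dimethylnona-2,6,8-trien-1-yl]oxy}diphenylsilane; 12 (2Z)-2-methylhept-2-en-6-yn-1-ol tert-butyldimethylsilyl ether
Product: 13 (2Z,6E,8E,14Z)-3,7,15-trimethylhexadeca-2,6,8,14-tetraen-10-yne-1,16-diol 1-O-tert-butyldiphenylsilyl 16-O-tert-butyldimethylsilyl ether
Conditions: PdCl2(PPh3)2 (cat.), CuI (cat.), Et3N, THF, rt
Reagents that add atoms: none
Why: Sonogashira coupling of the vinyl iodide with the terminal alkyne forms C9–C10 under mild amine conditions with retention of the E geometry and tolerates both silyl ethers.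

Step 8
Reactants: 13 (2Z,6E,8E,14Z)-3,7,15-trimethylhexadeca-2,6,8,14-tetraen-10-yne-1,16-diol 1-O-tert-butyldiphenylsilyl 16-O-tert-butyldimethylsilyl ether
Product: 15 racemic (6R*,9R*)-Z-ene-1,4-diol (2Z,7Z,14Z)-1-[(tert-butyldiphenylsilyl)oxy]-16-[(tert-butyldimethylsilyl)oxy]-3,7,15-trimethylhexadeca-2,7,14-trien-10-yne-6,9-diol, via cis-dioxine 14 (not isolated)
Conditions: O2, visible light, tetraphenylporphyrin (cat.), CH2Cl2, −78 °C; then argon purge, thiourea, MeOH, −78 °C to rt
Reagents that add atoms: dioxygen, O=O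
Why: Singlet oxygen, made by energy transfer from the photoexcited porphyrin, adds to the s-cis conformer of the C6=C7–C8=C9 diene in a concerted suprafacial [4+2] cycloaddition, the oxygen counterpart of a Diels–Alder reaction and the long-known endoperoxide formation from acyclic E,E-1,3-dienes; O–C6 and O–C9 form together and the double bond moves to C7=C8. The only ring closed is the temporary six-membered 3,6-dihydro-1,2-dioxine, closed by the cycloaddition itself and opened again in the same flask when thiourea reduces the O–O bond to the Z-ene-1,4-diol. C6 and C9 are the new stereocentres, and their cis relationship is dictated by the fixed 6E,8E geometry, which puts both outside substituents on the same ring face; the diene is achiral, so the pair is racemic at this stage. The step needs chemoselectivity for [4+2] over ene hydroperoxidation at C2=C3, at C14=C15 and at the allylic positions of the diene itself. This should be secured because the trisubstituted diene is the most electron-rich π system, has only hydrogens at its inside positions and a C7 methyl that favours the s-cis form, while both isolated alkenes are deactivated by allylic silyloxy groups and the alkyne is inert. Low temperature, an aprotic solvent and stopping at full diene consumption should keep the ene channel small.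

Step 9
Reactants: 15 racemic (6R*,9R*)-Z-ene-1,4-diol
Product: 16 (2Z,6R,7Z,9R,14Z)-1-[(tert-butyldiphenylsilyl)oxy]-16-[(tert-butyldimethylsilyl)oxy]-3,7,15-trimethylhexadeca-2,7,14-trien-10-yne-6,9-diol
Conditions: Burkholderia cepacia lipase (immobilised), vinyl acetate, t-BuOMe, 30 °C, stopped slightly past half conversion
Reagents that add atoms: none
Why: Enzymatic acylative kinetic resolution: by the empirical size rule for lipase acylation of secondary alcohols, with the slim alkynyl group as the smaller and the Z-alkenyl group as the larger substituent on C9, the 9S carbinol of the (6S,9S)-antipode should be acetylated, whereas the C6 carbinol, flanked by a fully substituted alkene carbon and a long chain, should be too hindered to react in either enantiomer, so the (6R,9R)-diol stays free, is separated from the monoacetate and gains enantiomeric purity when the reaction is run slightly past half conversion.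

Step 10
Reactants: 16 (6R,9R)-Z-ene-1,4-diol
Product: 17 (2Z,6R,7S,8R,9S,14Z)-7,8-epoxy-1-[(tert-butyldiphenylsilyl)oxy]-16-[(tert-butyldimethylsilyl)oxy]-3,7,15-trimethylhexadeca-2,14-dien-10-yne-6,9-diol
Conditions: VO(acac)2 (cat.), t-BuOOH, CH2Cl2, 0 °C
Reagents that add atoms: tert-butyl hydroperoxide, CC(C)(C)OO
Why: Vanadium-catalysed hydroxyl-directed epoxidation with an alkyl hydroperoxide should touch only the allylic C7=C8 alkene, and because allylic 1,3-strain in the Z-ene-1,4-diol turns both carbinol hydrogens inward and both hydroxyls to the same face, oxygen should be delivered syn to both of them, which sets C7 (and C8) relative to C6 and C9.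

Step 11
Reactants: 17 all-syn epoxy diol
Product: 19 (2Z,6R,7R,9R,10Z,14Z)-11-iodo-1-[(tert-butyldiphenylsilyl)oxy]-16-[(tert-butyldimethylsilyl)oxy]-3,7,15-trimethylhexadeca-2,10,14-triene-6,7,9-triol, via vinylalanate 18 (not isolated)
Conditions: NaAlH2(OCH2CH2OMe)2 (Red-Al), THF, 0 °C to rt; EtOAc, 0 °C; then I2, THF, −78 to 0 °C; aq. potassium sodium tartrate
Reagents that add atoms: iodine, II
Why: Two known hydroxyl-directed Red-Al reactions run in one flask: the C9 alkoxyaluminium hydride opens the epoxide at the secondary C8 (as in the reduction of 2,3-epoxy alcohols to 1,3-diols, leaving the C7–O bond and its configuration untouched) and adds trans across the propargylic alkyne with hydride at C10 and aluminium at C11 in a five-membered alanate, so that iodinolysis with retention should give the Z-vinyl iodide with iodine cis to C9.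

Step 12
Reactants: 19 Z-vinyl iodide triol; 20 carbon monoxide
Product: 21 (5R)-5-[(2R,3R,6Z)-8-[(tert-butyldiphenylsilyl)oxy]-2,3-dihydroxy-2,6-dimethyloct-6-en-1-yl]-3-[(3Z)-5-[(tert-butyldimethylsilyl)oxy]-4-methylpent-3-en-1-yl]furan-2(5H)-one
Conditions: PdCl2(PPh3)2 (cat.), CO (1 atm), Et3N, MeCN, 40 °C
Reagents that add atoms: carbon monoxide (20), [C-]#[O+]
Why: Palladium-catalysed carbonylative lactonisation: oxidative addition of zerovalent palladium to the vinyl iodide, CO insertion and capture of the acylpalladium by the cis C9 hydroxyl close the five-membered butenolide, while the C6 and C7 hydroxyls would need larger rings and the mild amine base should leave C9 untouched.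

Step 13
Reactants: 21 bis-silyl butenolide diol
Product: 22 (5R)-5-[(2R,3R,6Z)-8-[(tert-butyldiphenylsilyl)oxy]-2,3-dihydroxy-2,6-dimethyloct-6-en-1-yl]-3-[(3Z)-5-hydroxy-4-methylpent-3-en-1-yl]furan-2(5H)-one
Conditions: camphorsulfonic acid (cat.), MeOH/CH2Cl2, 0 °C
Reagents that add atoms: none
Why: Acid-catalysed methanolysis (silyl ether solvolysis) cleaves a primary tert-butyldimethylsilyl ether much faster than a tert-butyldiphenylsilyl ether, so only the C16 hydroxyl should be freed.

Step 14
Reactants: 22 C16 alcohol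
Product: 23 (2Z)-5-{(5R)-5-[(2R,3R,6Z)-8-[(tert-butyldiphenylsilyl)oxy]-2,3-dihydroxy-2,6-dimethyloct-6-en-1-yl]-2-oxo-2,5-dihydrofuran-3-yl}-2-methylpent-2-en-1-yl acetate
Conditions: AcCl, 2,4,6-collidine, CH2Cl2, −78 °C
Reagents that add atoms: acetyl chloride, CC(=O)Cl
Why: Low-temperature acetylation with acetyl chloride and a hindered pyridine base (nucleophilic acyl substitution) is selective for primary alcohols, so the C16 hydroxyl should be esterified while the hindered secondary C6 and tertiary C7 hydroxyls stay free.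

Step 15
Reactants: 23 C16 acetate with C1 silyl ether
Product: 24 (2Z)-5-{(5R)-5-[(2R,3R,6Z)-2,3,8-trihydroxy-2,6-dimethyloct-6-en-1-yl]-2-oxo-2,5-dihydrofuran-3-yl}-2-methylpent-2-en-1-yl acetate (CNP0184073.1)
Conditions: HF·pyridine, pyridine, THF, 0 °C to rt
Reagents that add atoms: none
Why: Fluoride-mediated desilylation under buffered, non-basic conditions should remove the tert-butyldiphenylsilyl group without cleaving or migrating the allylic acetate, epimerising C9 or triggering oxa-Michael addition of the C7 hydroxyl to the butenolide.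

Compound list
1 | nerol, (2Z)-3,7-dimethylocta-2,6-dien-1-ol | CC(C)=CCC/C(C)=C\CO | starting material
2 | neryl tert-butyldiphenylsilyl ether | CC(C)=CCC/C(C)=C\CO[Si](c1ccccc1)(c1ccccc1)C(C)(C)C | intermediate
3 | (2E,6Z)-8-[(tert-butyldiphenylsilyl)oxy]-2,6-dimethylocta-2,6-dien-1-ol | OC/C(C)=C/CC/C(C)=C\CO[Si](c1ccccc1)(c1ccccc1)C(C)(C)C | intermediate
4 | (2E,6Z)-8-[(tert-butyldiphenylsilyl)oxy]-2,6-dimethylocta-2,6-dienal | O=C/C(C)=C/CC/C(C)=C\CO[Si](c1ccccc1)(c1ccccc1)C(C)(C)C | intermediate
5 | iodoform | IC(I)I | starting material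
6 | tert-butyl{[(2Z,6E,8E)-9-iodo-3,7-dimethylnona-2,6,8-trien-1-yl]oxy}diphenylsilane (C1 to C9) | I/C=C/C(C)=C/CC/C(C)=C\CO[Si](c1ccccc1)(c1ccccc1)C(C)(C)C | intermediate
7 | 5-chloropent-1-yne | C#CCCCCl | starting material
8 | 5-iodopent-1-yne | C#CCCCI | intermediate (not isolated)
9 | (pent-4-yn-1-yl)triphenylphosphonium iodide | C#CCCC[P+](c1ccccc1)(c1ccccc1)c1ccccc1.[I-] | intermediate
10 | 1-[(tert-butyldimethylsilyl)oxy]propan-2-one | CC(=O)CO[Si](C)(C)C(C)(C)C | starting material
11 | pent-4-yn-1-ylidene(triphenyl)phosphorane (ylide) | C#CCCC=P(c1ccccc1)(c1ccccc1)c1ccccc1 | intermediate (not isolated)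
12 | tert-butyldimethyl{[(2Z)-2-methylhept-2-en-6-yn-1-yl]oxy}silane (C10 to C16) | C#CCC/C=C(C)\CO[Si](C)(C)C(C)(C)C | intermediate
13 | (2Z,6E,8E,14Z)-3,7,15-trimethylhexadeca-2,6,8,14-tetraen-10-yne-1,16-diol, C1 tert-butyldiphenylsilyl and C16 tert-butyldimethylsilyl ether (achiral dienyne) | CC(C)(C)[Si](C)(C)OC/C(C)=C\CCC#C/C=C/C(C)=C/CC/C(C)=C\CO[Si](c1ccccc1)(c1ccccc1)C(C)(C)C | intermediate
14 | racemic cis-3,6-dihydro-1,2-dioxine (6R*,9R*): O–O spans C6 and C9, ring alkene C7=C8 with the methyl on C7, C6 carries the C1 to C5 chain and C9 the alkynyl chain, both on one ring face | CC(C)(C)[Si](C)(C)OC/C(C)=C\CCC#C[C@H]1C=C(C)[C@@H](CC/C(C)=C\CO[Si](c2ccccc2)(c2ccccc2)C(C)(C)C)OO1 | intermediate (not isolated)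
15 | racemic (2Z,6R*,7Z,9R*,14Z)-1-[(tert-butyldiphenylsilyl)oxy]-16-[(tert-butyldimethylsilyl)oxy]-3,7,15-trimethylhexadeca-2,7,14-trien-10-yne-6,9-diol | CC(C)(C)[Si](C)(C)OC/C(C)=C\CCC#C[C@H](O)/C=C(C)\[C@H](O)CC/C(C)=C\CO[Si](c1ccccc1)(c1ccccc1)C(C)(C)C | intermediate
16 | (2Z,6R,7Z,9R,14Z)-1-[(tert-butyldiphenylsilyl)oxy]-16-[(tert-butyldimethylsilyl)oxy]-3,7,15-trimethylhexadeca-2,7,14-trien-10-yne-6,9-diol, single enantiomer | CC(C)(C)[Si](C)(C)OC/C(C)=C\CCC#C[C@H](O)/C=C(C)\[C@H](O)CC/C(C)=C\CO[Si](c1ccccc1)(c1ccccc1)C(C)(C)C | intermediate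
17 | (2Z,6R,7S,8R,9S,14Z)-7,8-epoxy-1-[(tert-butyldiphenylsilyl)oxy]-16-[(tert-butyldimethylsilyl)oxy]-3,7,15-trimethylhexadeca-2,14-dien-10-yne-6,9-diol (epoxide oxygen syn to both hydroxyls) | CC(C)(C)[Si](C)(C)OC/C(C)=C\CCC#C[C@H](O)[C@H]1O[C@@]1(C)[C@H](O)CC/C(C)=C\CO[Si](c2ccccc2)(c2ccccc2)C(C)(C)C | intermediate
18 | disodium bis-alanate after epoxide opening and hydroalumination, drawn in idealised form: O9 and C11 on one aluminium in a five-membered ring, O6 and O7 on a second aluminium, each aluminium carrying two 2-methoxyethoxy groups | CC(C)(C)[Si](C)(C)OC/C(C)=C\CC/C1=C/[C@H](O[Al-]1(OCCOC)OCCOC)C[C@@]2(C)O[Al-](OCCOC)(OCCOC)O[C@@H]2CC/C(C)=C\CO[Si](c3ccccc3)(c3ccccc3)C(C)(C)C.[Na+].[Na+] | intermediate (not isolated)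
19 | (2Z,6R,7R,9R,10Z,14Z)-11-iodo-1-[(tert-butyldiphenylsilyl)oxy]-16-[(tert-butyldimethylsilyl)oxy]-3,7,15-trimethylhexadeca-2,10,14-triene-6,7,9-triol | CC(C)(C)[Si](C)(C)OC/C(C)=C\CC/C(I)=C/[C@H](O)C[C@@](C)(O)[C@H](O)CC/C(C)=C\CO[Si](c1ccccc1)(c1ccccc1)C(C)(C)C | intermediate
20 | carbon monoxide | [C-]#[O+] | starting material
21 | (5R)-5-[(2R,3R,6Z)-8-[(tert-butyldiphenylsilyl)oxy]-2,3-dihydroxy-2,6-dimethyloct-6-en-1-yl]-3-[(3Z)-5-[(tert-butyldimethylsilyl)oxy]-4-methylpent-3-en-1-yl]furan-2(5H)-one | CC(C)(C)[Si](C)(C)OC/C(C)=C\CCC1=C[C@@H](C[C@@](C)(O)[C@H](O)CC/C(C)=C\CO[Si](c2ccccc2)(c2ccccc2)C(C)(C)C)OC1=O | intermediate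
22 | (5R)-5-[(2R,3R,6Z)-8-[(tert-butyldiphenylsilyl)oxy]-2,3-dihydroxy-2,6-dimethyloct-6-en-1-yl]-3-[(3Z)-5-hydroxy-4-methylpent-3-en-1-yl]furan-2(5H)-one | OC/C(C)=C\CCC1=C[C@@H](C[C@@](C)(O)[C@H](O)CC/C(C)=C\CO[Si](c2ccccc2)(c2ccccc2)C(C)(C)C)OC1=O | intermediate
23 | (2Z)-5-{(5R)-5-[(2R,3R,6Z)-8-[(tert-butyldiphenylsilyl)oxy]-2,3-dihydroxy-2,6-dimethyloct-6-en-1-yl]-2-oxo-2,5-dihydrofuran-3-yl}-2-methylpent-2-en-1-yl acetate | CC(=O)OC/C(C)=C\CCC1=C[C@@H](C[C@@](C)(O)[C@H](O)CC/C(C)=C\CO[Si](c2ccccc2)(c2ccccc2)C(C)(C)C)OC1=O | intermediate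
24 | (2Z)-5-{(5R)-5-[(2R,3R,6Z)-2,3,8-trihydroxy-2,6-dimethyloct-6-en-1-yl]-2-oxo-2,5-dihydrofuran-3-yl}-2-methylpent-2-en-1-yl acetate, CNP0184073.1 (6R,7R,9R in chain numbering) | CC(=O)OC/C(C)=C\CCC1=C[C@@H](C[C@@](C)(O)[C@H](O)CC/C(C)=C\CO)OC1=O | target

Total step count: 15.
Longest linear sequence: 13 steps (steps 1 to 4 and 7 to 15).

Steps most likely to fail

1. Step 8 (key step). What may go wrong: ene-type hydroperoxidation at C2=C3, at C14=C15 or at the allylic positions of the diene may outrun the cycloaddition, or the addition may turn stepwise and lose the cis relationship. Fallback, setting out from silyl ether 2 and returning at diol 16, so that steps 8 and 9 are both bypassed: the Z-ene-1,4-diol is built on a butenolide template without singlet oxygen. Epoxidation of the distal alkene of 2 with mCPBA should give the racemic 6,7-epoxide F1 as the main product, and periodic acid cleavage of it should give the aldehyde (4Z)-6-[(tert-butyldiphenylsilyl)oxy]-4-methylhex-4-enal F2 with loss of acetone. Asymmetric addition of methyl propiolate with Me2Zn and the ProPhenol ligand antipode that delivers the 4R carbinol should lead to the γ-hydroxy ynoate F3 whose carbinol carbon is the future C6. Syn addition of Me2CuLi at −78 °C followed by lactonisation in the flask should give the 5R-configured 4-methylbutenolide F4 in which the ring holds C6 and C9 cis on C7=C8. Reduction with i-Bu2AlH at −78 °C and an acid-free work-up should give the lactol F5 as both anomers. The lithium acetylide F6 made from enyne 12 with n-BuLi should then add to the open hydroxy-enal form of the lactol and give diol 16 together with its C9 epimer F7 which is removed by chromatography.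

2. Step 9. What may go wrong: the enzyme may discriminate poorly or turn over slowly because both carbinols carry two large groups, and the wanted enantiomer may itself be acylated at O6, the locally mirror-related site. Fallback, setting out from racemic diol 15 and returning at diol 16: resolution through covalent diastereomers. Both hydroxyls of 15 are esterified with (S)-O-methylmandelic acid using DCC and catalytic DMAP in CH2Cl2 at 0 °C. The (6R,9R)-bis-mandelate F8 is separated by chromatography from the (6S,9S)-bis-mandelate F9 and the latter is discarded. Methanolysis of F8 with K2CO3 in MeOH at rt should return 16.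

3. Step 11. What may go wrong: one reagent has to do two jobs, so hydride may also enter at C7 through the C6 alkoxide, hydroalumination may stall on the polyalkoxide aggregate, the vinylalanate may be protonated before iodine reaches it, or a silyl ether may be lost on long exposure. Fallback, setting out from epoxy diol 17 and returning at vinyl iodide 19: the two events are separated and aluminium is replaced by silicon. LiBHEt3 in THF at 0 °C should open the epoxide at the less substituted C8 and leave the alkyne untouched, giving the alkynyl triol F10 with the tertiary C7 hydroxyl intact. Ruthenium-catalysed trans-hydrosilylation with benzyldimethylsilane and [(C5Me5)Ru(MeCN)3]PF6 should place silicon on C11, distal to the propargylic hydroxyl, giving the Z-vinylsilane triol F11 with silicon cis to C9. Iododesilylation of this vinylsilane with N-iodosuccinimide in hexafluoroisopropanol, with retention, should then give 19.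

Further compounds
F1 | step 8 | 6,7-epoxide of silyl ether 2 (racemic), tert-butyl{[(2Z)-5-(3,3-dimethyloxiran-2-yl)-3-methylpent-2-en-1-yl]oxy}diphenylsilane | CC1(C)OC1CC/C(C)=C\CO[Si](c2ccccc2)(c2ccccc2)C(C)(C)C
F2 | step 8 | (4Z)-6-[(tert-butyldiphenylsilyl)oxy]-4-methylhex-4-enal | O=CCC/C(C)=C\CO[Si](c1ccccc1)(c1ccccc1)C(C)(C)C
F3 | step 8 | methyl (4R,7Z)-9-[(tert-butyldiphenylsilyl)oxy]-4-hydroxy-7-methylnon-7-en-2-ynoate | COC(=O)C#C[C@H](O)CC/C(C)=C\CO[Si](c1ccccc1)(c1ccccc1)C(C)(C)C
F4 | step 8 | (5R)-5-[(3Z)-5-[(tert-butyldiphenylsilyl)oxy]-3-methylpent-3-en-1-yl]-4-methylfuran-2(5H)-one | CC1=CC(=O)O[C@@H]1CC/C(C)=C\CO[Si](c2ccccc2)(c2ccccc2)C(C)(C)C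
F5 | step 8 | (5R)-5-[(3Z)-5-[(tert-butyldiphenylsilyl)oxy]-3-methylpent-3-en-1-yl]-4-methyl-2,5-dihydrofuran-2-ol (lactol, both anomers) | CC1=CC(O)O[C@@H]1CC/C(C)=C\CO[Si](c2ccccc2)(c2ccccc2)C(C)(C)C
F6 | step 8 | lithium acetylide of enyne 12 | [Li]C#CCC/C=C(C)\CO[Si](C)(C)C(C)(C)C
F7 | step 8 | (6R,9S)-diol, the C9 epimer of 16 | CC(C)(C)[Si](C)(C)OC/C(C)=C\CCC#C[C@@H](O)/C=C(C)\[C@H](O)CC/C(C)=C\CO[Si](c1ccccc1)(c1ccccc1)C(C)(C)C
F8 | step 9 | bis-(S)-O-methylmandelate of the (6R,9R)-diol | CC(C)(C)[Si](C)(C)OC/C(C)=C\CCC#C[C@H](OC(=O)[C@@H](OC)c1ccccc1)/C=C(C)\[C@H](OC(=O)[C@@H](OC)c1ccccc1)CC/C(C)=C\CO[Si](c1ccccc1)(c1ccccc1)C(C)(C)C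
F9 | step 9 | bis-(S)-O-methylmandelate of the (6S,9S)-diol | CC(C)(C)[Si](C)(C)OC/C(C)=C\CCC#C[C@@H](OC(=O)[C@@H](OC)c1ccccc1)/C=C(C)\[C@@H](OC(=O)[C@@H](OC)c1ccccc1)CC/C(C)=C\CO[Si](c1ccccc1)(c1ccccc1)C(C)(C)C
F10 | step 11 | (2Z,6R,7R,9R,14Z)-1-[(tert-butyldiphenylsilyl)oxy]-16-[(tert-butyldimethylsilyl)oxy]-3,7,15-trimethylhexadeca-2,14-dien-10-yne-6,7,9-triol | CC(C)(C)[Si](C)(C)OC/C(C)=C\CCC#C[C@H](O)C[C@@](C)(O)[C@H](O)CC/C(C)=C\CO[Si](c1ccccc1)(c1ccccc1)C(C)(C)C
F11 | step 11 | Z-vinylsilane triol, benzyldimethylsilyl on C11 cis to C9 | CC(C)(C)[Si](C)(C)OC/C(C)=C\CC/C(=C/[C@H](O)C[C@@](C)(O)[C@H](O)CC/C(C)=C\CO[Si](c1ccccc1)(c1ccccc1)C(C)(C)C)[Si](C)(C)Cc1ccccc1
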